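Isochromanone numbering: C1 (lactone C=O), O2, C3, C4, then ring A = C4a, C5, C6 (OMe), C7, C8 (OH), C8a; ring B is the lactone.
Cuts, in retrosynthetic order: the C1–O2 lactone bond; the ring A bonds C4a–C5 and C8–C8a (diene + ynoate); the C4–C4a bond between the propargylic CH2 and the alkyne (epoxide + propiolate); the side-chain bond between the first and second carbon beyond C3 (epichlorohydrin + C10 Grignard reagent).
Enabling feature: ring A holds oxygen at C6 and C8 (meta), the carboxyl carbon C1 on C8a beside the C8 oxygen, and the C4 methylene on C4a. This is what remains when a 1,1,3-trioxygenated buta-1,3-diene adds across a –CH2–C≡C–CO2Me unit and the adduct aromatises.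
Forward order: the chain is joined first (Grignard reagent + (R)-epichlorohydrin, epoxide, lithiated methyl propiolate), ring A is then made from the acyclic ynoate by [4+2] cycloaddition/aromatisation, and ring B closes last when the silyl groups are removed.
Stereochemistry: the lone stereocentre C3 (R) is taken from (R)-epichlorohydrin; no later step makes or breaks a bond at that carbon.

Key step: step 7

Remark on the chemistry: the siloxydiene is drawn as its E ketene acetal, and the cycloadduct should form as both epimers at its ketal carbon (left unspecified in its SMILES); both elements vanish on aromatisation. Both hydroxyls are carried as tert-butyldimethylsilyl ethers so that one acid treatment ends the synthesis.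

Step 1
Reactants: 1 10-bromodecan-1-ol
Product: 2 tert-butyl[(10-bromodecyl)oxy]dimethylsilane
Conditions: TBSCl, imidazole, CH2Cl2, 0 °C to rt
Reagents that add atoms: tert-butyldimethylsilyl chloride, CC(C)(C)[Si](C)(C)Cl
Why: Imidazole-promoted O-silylation (silyl ether formation) of the primary alcohol is fast and leaves the primary bromide untouched, giving a bromide fit for Grignard formation.

Step 2
Reactants: 2 tert-butyl[(10-bromodecyl)oxy]dimethylsilane; 3 (R)-epichlorohydrin
Product: 5 (2R)-13-(tert-butyldimethylsilyloxy)-1-chlorotridecan-2-ol, via Grignard reagent 4 (not isolated)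
Conditions: Mg, THF, 45 °C; then 3, CuI (10 mol%), THF, −40 to −20 °C; then H2O
Reagents that add atoms: none
Why: CuI-catalysed Grignard opening of a terminal epoxide (SN2 at the unsubstituted ring carbon, the C–Cl bond spared at low temperature) lengthens the chain without touching the carbinol carbon, so the (R) configuration is carried over from 3.

Step 3
Reactants: 5 (2R)-13-(tert-butyldimethylsilyloxy)-1-chlorotridecan-2-ol
Product: 6 (2R)-2-[11-(tert-butyldimethylsilyloxy)undecyl]oxirane
Conditions: NaOH (powdered), Et2O, rt
Reagents that add atoms: none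
Why: Base-induced closure of the chlorohydrin (intramolecular Williamson ether synthesis, 3-exo-tet) displaces chloride at the primary carbon, so the stereocentre is retained and the new terminal epoxide offers its CH2 to the next nucleophile.

Step 4
Reactants: 6 (2R)-2-[11-(tert-butyldimethylsilyloxy)undecyl]oxirane; 7 methyl propiolate
Product: 9 methyl (5R)-16-(tert-butyldimethylsilyloxy)-5-hydroxyhexadec-2-ynoate, via lithiated methyl propiolate 8 (not isolated)
Conditions: 7, n-BuLi, THF, −90 °C; BF3·OEt2; then 6, −90 to −78 °C; then H2O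
Reagents that add atoms: none
Why: In this Yamaguchi–Hirao alkynylation the ester-bearing lithium acetylide, kept cold, opens the BF3-activated epoxide at its terminal carbon by SN2, giving the δ-hydroxy ynoate with the carbinol stereocentre untouched.

Step 5
Reactants: 9 methyl (5R)-16-(tert-butyldimethylsilyloxy)-5-hydroxyhexadec-2-ynoate
Product: 10 methyl (5R)-5,16-bis(tert-butyldimethylsilyloxy)hexadec-2-ynoate
Conditions: TBSOTf, 2,6-lutidine, CH2Cl2, −78 to 0 °C
Reagents that add atoms: tert-butyldimethylsilyl trifluoromethanesulfonate, CC(C)(C)[Si](C)(C)OS(=O)(=O)C(F)(F)F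
Why: Silyl ether formation with the silyl triflate and a hindered non-nucleophilic base avoids conjugate addition to the ynoate and removes the only acidic proton, which would otherwise consume the silyl ketene acetal in the cycloaddition.

Step 6
Reactants: 11 methyl (E)-3-methoxybut-2-enoate
Product: 13 (1E)-1,3-dimethoxy-1-(trimethylsilyloxy)buta-1,3-diene, via lithium dienolate 12 (not isolated)
Conditions: LiN(iPr)2, THF, −78 °C; then TMSCl, −78 °C to rt; distillation
Reagents that add atoms: chlorotrimethylsilane, C[Si](C)(C)Cl
Why: Kinetic γ-deprotonation of the β-methoxy enoate by the lithium amide gives the extended enolate, and its O-silylation (silyl ketene acetal formation) should deliver the 1,1,3-trioxygenated diene.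

Step 7
Reactants: 10 methyl (5R)-5,16-bis(tert-butyldimethylsilyloxy)hexadec-2-ynoate; 13 (1E)-1,3-dimethoxy-1-(trimethylsilyloxy)buta-1,3-diene
Product: 16 methyl 2-[(2R)-2,13-bis(tert-butyldimethylsilyloxy)tridecyl]-6-hydroxy-4-methoxybenzoate, via cyclohexadiene cycloadduct 14 (not isolated), via aryl trimethylsilyl ether 15 (not isolated)
Conditions: 13 (3 equiv, two portions), toluene, sealed tube, 125 °C; then K2CO3 (cat.), MeOH, 0 °C
Reagents that add atoms: none
Why: The electron-rich diene adds across the electron-poor triple bond in a concerted but asynchronous normal-demand Diels–Alder reaction, its CH2 terminus (largest HOMO coefficient) bonding ahead to the ynoate β-carbon (future C4a) while the ketene-acetal carbon joins the α-carbon (future C8a). The closest known reaction type is the thermal addition of 1,1,3-trioxygenated butadienes to acetylenic esters with aromatisation to resorcylates, which accepts an alkyl group on the β-carbon when heated with excess diene. Ring A is closed intermolecularly by this single [4+2] event, the two sigma bonds C4a–C5 and C8–C8a forming together to give cyclohexa-1,4-diene 14, which should aromatise by 1,4-elimination of methanol (C5–H and the C8 ketal methoxy) to aryl silyl ether 15, methanolysed in the second stage to the hydrogen-bonded C8 phenol. No stereocentre remains in the new ring, since the ketal carbon of 14 becomes sp2, and C3 is shielded from the reacting carbons by C4 and keeps its (R) configuration. Only regioselectivity is required, and it is secured by pairing the nucleophilic diene terminus with the electrophilic β-carbon of the ynoate, which also delivers the two ring oxygens already differentiated as C6–OMe and C8–OH.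

Step 8
Reactants: 16 methyl 2-[(2R)-2,13-bis(tert-butyldimethylsilyloxy)tridecyl]-6-hydroxy-4-methoxybenzoate
Product: 18 (3R)-8-hydroxy-3-(11-hydroxyundecyl)-6-methoxy-3,4-dihydro-1H-isochromen-1-one, via diol ester 17 (not isolated)
Conditions: p-TsOH·H2O (20 mol%), MeOH, 40 °C; then toluene, 80 °C
Reagents that add atoms: none
Why: Acid-catalysed methanolysis removes both silyl ethers, and the freed C3 hydroxyl then closes ring B by intramolecular transesterification (6-exo-trig lactonisation) as methanol is driven off in warm toluene; the C3–O bond is never broken, so the (R) configuration is retained, and the remote primary hydroxyl cannot compete because it would have to form a large ring.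

Compound list
1 | 10-bromodecan-1-ol | OCCCCCCCCCCBr | starting material
2 | tert-butyl[(10-bromodecyl)oxy]dimethylsilane | BrCCCCCCCCCCO[Si](C)(C)C(C)(C)C | intermediate
3 | (R)-epichlorohydrin | ClC[C@H]1CO1 | starting material
4 | [10-(tert-butyldimethylsilyloxy)decyl]magnesium bromide (not isolated) | Br[Mg]CCCCCCCCCCO[Si](C)(C)C(C)(C)C | intermediate
5 | (2R)-13-(tert-butyldimethylsilyloxy)-1-chlorotridecan-2-ol | ClC[C@H](O)CCCCCCCCCCCO[Si](C)(C)C(C)(C)C | intermediate
6 | (2R)-2-[11-(tert-butyldimethylsilyloxy)undecyl]oxirane | CC(C)(C)[Si](C)(C)OCCCCCCCCCCC[C@@H]1CO1 | intermediate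
7 | methyl propiolate | C#CC(=O)OC | starting material
8 | methyl 3-lithioprop-2-ynoate (not isolated) | [Li]C#CC(=O)OC | intermediate
9 | methyl (5R)-16-(tert-butyldimethylsilyloxy)-5-hydroxyhexadec-2-ynoate | COC(=O)C#CC[C@H](O)CCCCCCCCCCCO[Si](C)(C)C(C)(C)C | intermediate
10 | methyl (5R)-5,16-bis(tert-butyldimethylsilyloxy)hexadec-2-ynoate | COC(=O)C#CC[C@H](O[Si](C)(C)C(C)(C)C)CCCCCCCCCCCO[Si](C)(C)C(C)(C)C | intermediate
11 | methyl (E)-3-methoxybut-2-enoate | CO/C(C)=C/C(=O)OC | starting material
12 | lithium 1,3-dimethoxybuta-1,3-dien-1-olate (not isolated) | C=C(OC)/C=C(\OC)[O-].[Li+] | intermediate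
13 | (1E)-1,3-dimethoxy-1-(trimethylsilyloxy)buta-1,3-diene | C=C(OC)/C=C(\OC)O[Si](C)(C)C | intermediate
14 | methyl 2-[(2R)-2,13-bis(tert-butyldimethylsilyloxy)tridecyl]-4,6-dimethoxy-6-(trimethylsilyloxy)cyclohexa-1,4-diene-1-carboxylate (both ketal epimers, not isolated) | COC(=O)C1=C(C[C@H](O[Si](C)(C)C(C)(C)C)CCCCCCCCCCCO[Si](C)(C)C(C)(C)C)CC(OC)=CC1(OC)O[Si](C)(C)C | intermediate
15 | methyl 2-[(2R)-2,13-bis(tert-butyldimethylsilyloxy)tridecyl]-4-methoxy-6-(trimethylsilyloxy)benzoate (not isolated) | COC(=O)c1c(O[Si](C)(C)C)cc(OC)cc1C[C@H](O[Si](C)(C)C(C)(C)C)CCCCCCCCCCCO[Si](C)(C)C(C)(C)C | intermediate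
16 | methyl 2-[(2R)-2,13-bis(tert-butyldimethylsilyloxy)tridecyl]-6-hydroxy-4-methoxybenzoate | COC(=O)c1c(O)cc(OC)cc1C[C@H](O[Si](C)(C)C(C)(C)C)CCCCCCCCCCCO[Si](C)(C)C(C)(C)C | intermediate
17 | methyl 2-[(2R)-2,13-dihydroxytridecyl]-6-hydroxy-4-methoxybenzoate (not isolated) | COC(=O)c1c(O)cc(OC)cc1C[C@H](O)CCCCCCCCCCCO | intermediate
18 | (3R)-8-hydroxy-3-(11-hydroxyundecyl)-6-methoxy-3,4-dihydro-1H-isochromen-1-one | COc1cc(O)c2c(c1)C[C@@H](CCCCCCCCCCCO)OC2=O | target

Total step count: 8. Longest linear sequence: 7 steps (steps 1, 2, 3, 4, 5, 7, 8 from 10-bromodecan-1-ol); step 6 is a one-step side branch.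

Steps most likely to fail

Step 7. The cycloaddition to a β-alkyl ynoate is slow, so thermal decay or adventitious hydrolysis of the silyl ketene acetal may outrun it. Aromatisation could also proceed in part by loss of silanol instead of methanol, which would leave the C8 oxygen methylated. The fallback sets out from 10 and keeps the same two ring bonds but uses a more robust diene. Dimedone is bis-silylated (Et3N, TMSOTf, Et2O, 0 °C) to 5,5-dimethyl-1,3-bis(trimethylsilyloxy)cyclohexa-1,3-diene F1. Heating F1 with 10 (neat, 150 °C) should give the bicyclo[2.2.2]octadiene adduct methyl 3-[(2R)-2,13-bis(tert-butyldimethylsilyloxy)tridecyl]-8,8-dimethyl-1,5-bis(trimethylsilyloxy)bicyclo[2.2.2]octa-2,5-diene-2-carboxylate F2. Under the same heating F2 should expel 2-methylpropene by retro-Diels–Alder (Alder–Rickert) reaction to methyl 2-[(2R)-2,13-bis(tert-butyldimethylsilyloxy)tridecyl]-4,6-bis(trimethylsilyloxy)benzoate F3. Methanolysis (K2CO3 cat., MeOH, 0 °C) then gives methyl 2-[(2R)-2,13-bis(tert-butyldimethylsilyloxy)tridecyl]-4,6-dihydroxybenzoate F4. Both oxygens arrive as silyl ethers, so no ambiguity in the leaving group arises. Selective methylation of the 4-hydroxyl (MeI 1.05 equiv, K2CO3, acetone, rt; the 6-hydroxyl is hydrogen-bonded to the ester) rejoins the route at 16.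

Step 4. The lithiated propiolate decomposes readily above −78 °C, and BF3 may divert the epoxide (rearrangement, opening by fluoride, loss of the primary silyl ether), so conversion may be poor. The fallback sets out from 6 and builds the ynoate without a Lewis acid. Opening with LiC≡CH·H2NCH2CH2NH2 (DMSO, rt) should give (4R)-15-(tert-butyldimethylsilyloxy)pentadec-1-yn-4-ol F5. Silylation (TBSCl, imidazole, DMF) gives (4R)-4,15-bis(tert-butyldimethylsilyloxy)pentadec-1-yne F6. Deprotonation (n-BuLi, THF, −78 °C) gives [(4R)-4,15-bis(tert-butyldimethylsilyloxy)pentadec-1-yn-1-yl]lithium F7, which is trapped with ClCO2Me to rejoin the route at 10.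

Step 2. Wurtz-type homocoupling during Grignard formation would lower the yield. Competing attack at the chloromethyl carbon (direct displacement of chloride) would lead, after ring closure, to the enantiomeric epoxide and so erode enantiomeric purity. The fallback sets out from Grignard reagent 4 and takes the stereocentre from a resolution instead. Coupling with allyl bromide (CuI cat., THF, 0 °C) should give tert-butyldimethyl(tridec-12-en-1-yloxy)silane F8. Epoxidation (mCPBA, CH2Cl2, 0 °C) gives racemic 2-[11-(tert-butyldimethylsilyloxy)undecyl]oxirane F9. Hydrolytic kinetic resolution follows (H2O 0.55 equiv, 0.5 mol% of the (salen)Co(OAc) complex of trivalent cobalt, in the ligand enantiomer that hydrolyses the (S)-epoxide, (R,R) by the usual correlation for alkyl oxiranes). It should leave the (R)-epoxide and rejoin the route at 6, at the cost of at most half the material.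

Further compounds
F1 | step 7 | 5,5-dimethyl-1,3-bis(trimethylsilyloxy)cyclohexa-1,3-diene | CC1(C)CC(O[Si](C)(C)C)=CC(O[Si](C)(C)C)=C1
F2 | step 7 | methyl 3-[(2R)-2,13-bis(tert-butyldimethylsilyloxy)tridecyl]-8,8-dimethyl-1,5-bis(trimethylsilyloxy)bicyclo[2.2.2]octa-2,5-diene-2-carboxylate (bridgehead epimers, not isolated) | COC(=O)C1=C(C[C@H](O[Si](C)(C)C(C)(C)C)CCCCCCCCCCCO[Si](C)(C)C(C)(C)C)C2C(C)(C)CC1(O[Si](C)(C)C)C=C2O[Si](C)(C)C
F3 | step 7 | methyl 2-[(2R)-2,13-bis(tert-butyldimethylsilyloxy)tridecyl]-4,6-bis(trimethylsilyloxy)benzoate (not isolated) | COC(=O)c1c(O[Si](C)(C)C)cc(O[Si](C)(C)C)cc1C[C@H](O[Si](C)(C)C(C)(C)C)CCCCCCCCCCCO[Si](C)(C)C(C)(C)C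
F4 | step 7 | methyl 2-[(2R)-2,13-bis(tert-butyldimethylsilyloxy)tridecyl]-4,6-dihydroxybenzoate | COC(=O)c1c(O)cc(O)cc1C[C@H](O[Si](C)(C)C(C)(C)C)CCCCCCCCCCCO[Si](C)(C)C(C)(C)C
F5 | step 4 | (4R)-15-(tert-butyldimethylsilyloxy)pentadec-1-yn-4-ol | C#CC[C@H](O)CCCCCCCCCCCO[Si](C)(C)C(C)(C)C
F6 | step 4 | (4R)-4,15-bis(tert-butyldimethylsilyloxy)pentadec-1-yne | C#CC[C@H](O[Si](C)(C)C(C)(C)C)CCCCCCCCCCCO[Si](C)(C)C(C)(C)C
F7 | step 4 | [(4R)-4,15-bis(tert-butyldimethylsilyloxy)pentadec-1-yn-1-yl]lithium (not isolated) | [Li]C#CC[C@H](O[Si](C)(C)C(C)(C)C)CCCCCCCCCCCO[Si](C)(C)C(C)(C)C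
F8 | step 2 | tert-butyldimethyl(tridec-12-en-1-yloxy)silane | C=CCCCCCCCCCCCO[Si](C)(C)C(C)(C)C
F9 | step 2 | racemic 2-[11-(tert-butyldimethylsilyloxy)undecyl]oxirane | CC(C)(C)[Si](C)(C)OCCCCCCCCCCCC1CO1
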